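The route rests on opening the spiro dihydropyran ring (O1'–C8–C13–C4'–C4a'=C8a') at O1'–C8 and C4'–C4a'. The feature used is that the tertiary ether carbon C8 of the nine-membered ring sits one carbon (C13) from the isobutyl-bearing C4': C8 becomes a nor-ketone, C13≡C4' an alkyne, and O1'–C8a'=C4a' a syncarpic enol ether. Heating the tertiary propargyl enol ether sets off a propargyl Claisen shift, enol-to-allene hydrogen transfer and oxa-6π electrocyclisation, which forms C4'–C4a', re-forms O1'–C8 and closes the spiro 2H-pyran in one operation. The precursor is the 4,5-epoxy-norcaryophyllane carrying on C8 a 4-methylpentynyl group and the syncarpic enol ether oxygen.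

Key step: step 5

Remark: caryophyllane numbering (C1–C15) is used for the terpene part and primed chromene locants (O1', C2' = C8, C3' = C13, C4', C4a', C5' to C8', C8a') for the pyran-dione part. The stereo elements that the key step erases (the C8 configuration of its precursors, the allene axis and the C8=C13 geometry of its two intermediates) are not controlled, and the SMILES of those two intermediates fix only the stereocentres that are carried through.

Step 1
Reactants: 1 (−)-caryophyllene oxide
Product: 3 kobusone, via spiro ozonide 2 (not isolated)
Conditions: O3, CH2Cl2, −78 °C; then PPh3, −78 °C → rt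
Reagents that add atoms: ozone, [O-][O+]=O
Why: Ozonolysis (Criegee cleavage) of the exocyclic C8=C13 bond, the only C=C present, removes C13 as formaldehyde and leaves the C8 ketone once the ozonide is reduced; the epoxide is inert to ozone and to PPh3 in the cold, and no stereocentre is touched.

Step 2
Reactants: 3 kobusone; 4 4-methylpent-1-yne
Product: 5 C8 propargylic alcohol (8R epimer drawn)
Conditions: 4, n-BuLi, THF, −78 °C; then 3, −78 °C; AcOH, −78 °C → rt
Reagents that add atoms: none
Why: 1,2-Addition of a lithium acetylide, a weakly basic nucleophile that adds to enolisable ketones and leaves a trisubstituted epoxide alone without a Lewis acid, forms C8–C13; the alkoxide is protonated cold before it can attack the epoxide across the ring, and the facial outcome at C8 is immaterial because both epimers converge once C8 becomes trigonal in step 5.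

Step 3
Reactants: 6 syncarpic acid
Product: 7 syncarpic acid chloride (5-chloro-2,2,6,6-tetramethylcyclohex-4-ene-1,3-dione)
Conditions: (COCl)2, DMF (cat.), CH2Cl2, 0 °C → rt
Reagents that add atoms: oxalyl chloride, O=C(Cl)C(Cl)=O
Why: Vilsmeier-type activation of the enol oxygen followed by chloride addition–elimination turns the vinylogous acid into its chloride; the enolisable dione unit is symmetric and the third ketone lies between two quaternary carbons, so only one chloro-enone can form.

Step 4
Reactants: 5 C8 propargylic alcohol; 7 syncarpic acid chloride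
Product: 9 tertiary propargyl enol ether of syncarpic acid, via potassium alkoxide 8 (not isolated)
Conditions: KHMDS, THF, −78 °C; then 7, −78 → −20 °C
Reagents that add atoms: none
Why: Addition–elimination of the tertiary propargylic alkoxide at the β-carbon of the vinylogous acid chloride (the enone counterpart of the SNAr ether synthesis from such alkoxides) forms O–C8a' without touching C8; 7 has no acidic hydrogen and can only act as the electrophile, and making and consuming the alkoxide below −20 °C should keep transannular attack on the 4,5-epoxide and retro-alkynylation slow.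

Step 5
Reactants: 9 tertiary propargyl enol ether of syncarpic acid
Product: 12 spiro 2H-pyran epoxide, via allenyl triketone 10 (not isolated), via oxatriene 11 (not isolated)
Conditions: o-xylene, 2,6-lutidine (0.2 equiv), 140 °C, sealed tube
Reagents that add atoms: none
Why: On heating, the enone α-carbon C4a' bonds to the alkyne terminus C4' in a concerted [3,3] (propargyl Claisen) shift that breaks the tertiary C8–O bond and gives allenyl triketone 10; its enol hands the hydroxyl hydrogen to the central allene carbon C13 (1,5-shift, lutidine as proton shuttle) to give 1-oxatriene 11, whose thermal disrotatory oxa-6π electrocyclisation joins O1' to C8. The same sequence converts aryl and 1,3-dione enol 1,1-dialkylpropargyl ethers into 2H-chromenes and fused 2H-pyrans on heating. The single ring closed, the spiro pyran, forms by six-atom electrocyclic closure of the O=C8a'–C4a'=C4'–C13=C8 triene onto C8 and not by an ionic cyclisation, so C8 never carries a cation or radical next to the cyclobutane. C8 is the only new stereocentre and is set in this closure; because the closure is reversible at 140 °C the two C8 epimers can exchange through 11, and the epimer with O1' on the outer, exposed face of the former C8=C13 bond is expected to dominate, the folded trans-fused C1/C9 bicycle being the controlling element. The step needs O–C8 six-ring closure rather than O–C13 five-ring closure to a furan; metal-free conditions, the symmetric triketone (either carbonyl gives the same pyran) and the fully substituted C8 (which favours the closed 2H-pyran over the open dienone) should secure this, while the tertiary propargylic centre and the acceptor-substituted vinyl ether speed the [3,3] shift and the lutidine keeps the acidic triketone from opening the epoxide.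

Step 6
Reactants: 12 spiro 2H-pyran epoxide
Product: 13 spiro dihydropyran epoxide (8S,4'S)
Conditions: H2 (1 atm), 10% Pd/C, EtOAc, rt
Reagents that add atoms: none
Why: Heterogeneous syn-hydrogenation of C3'=C4', the only C=C that is not a tetrasubstituted push–pull enol ether, should occur from the pyran face flanked by the C7 methylene and away from the C9 methine that carries the cyclobutane, which puts the new C4' hydrogen syn to C7 and the isobutyl group cis to C9 (4'S); the epoxide and the tertiary C8–O bond are expected to survive neutral Pd/C in ethyl acetate.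

Step 7
Reactants: 13 spiro dihydropyran epoxide
Product: 14 allylic alcohol (4(12)-en-5-ol, 5R)
Conditions: Et2Al(TMP) (from TMPH, n-BuLi and Et2AlCl), PhMe, 0 °C → rt; aq. potassium sodium tartrate
Reagents that add atoms: none
Why: Aluminium amide isomerisation of an epoxide to an allylic alcohol, in which aluminium binds the epoxide oxygen and the hindered amide removes a syn β-hydrogen from the C12 methyl through a cyclic transition state, breaks C4–O while C5–O and the 5R configuration are kept; the reagent avoids the α-lithiation and transannular carbenoid insertion that lithium amides cause in medium-ring epoxides, the molecule has no enolisable carbonyl, and any 3-en-5-ol regioisomer would converge on 16 in steps 8 and 9.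

Step 8
Reactants: 14 allylic alcohol
Product: 15 exo-methylene enone (4(12)-en-5-one)
Conditions: DMP, pyridine, CH2Cl2, 0 °C → rt
Reagents that add atoms: none
Why: Dess–Martin oxidation of the secondary allylic alcohol under buffered, non-acidic conditions gives the α-methylene ketone, deliberately erasing C5 so that it can be reset in step 10; the product is taken on at once because α-methylene ketones add nucleophiles and dimerise.

Step 9
Reactants: 15 exo-methylene enone
Product: 16 (3Z)-3-en-5-one
Conditions: RhCl3·3H2O (5 mol%), EtOH, 70 °C
Reagents that add atoms: none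
Why: Rhodium hydride alkene isomerisation (reversible Rh–H addition to the exocyclic alkene and β-hydride elimination toward C3) moves the double bond into the ring, and under these equilibrating conditions the trisubstituted conjugated endocyclic enone is favoured over the 1,1-disubstituted exocyclic one and the cis (Z) ring alkene over the strained trans isomer of a nine-membered ring.

Step 10
Reactants: 16 (3Z)-3-en-5-one
Product: 17 tomentodione P
Conditions: (R)-2-methyl-CBS-oxazaborolidine (1 equiv), catecholborane, PhMe, −78 → −40 °C; MeOH, then 1 M NaOH wash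
Reagents that add atoms: none
Why: Corey–Bakshi–Shibata reduction, with the C3=C4 alkenyl branch as the large and the C6 methylene as the small ketone substituent, should deliver hydride from the face that gives the 5S alcohol by 1,2-addition, while the vinylogous ester carbonyl C5' and the C7' ketone between two quaternary carbons are too unreactive and too hindered to compete at −78 °C.

Compound list
1 | (−)-caryophyllene oxide, (1R,4R,5R,9S)-4,5-epoxycaryophyll-8(13)-ene | C[C@@]12CC[C@@H]3[C@H](CC3(C)C)C(=C)CC[C@H]1O2 | starting material
2 | spiro ozonide: 1,2,4-trioxolane spiro-fused at C8 of the 4,5-epoxy-norcaryophyllane with C13 as the ring CH2; both C8 epimers; not isolated | C[C@@]12CC[C@@H]3[C@H](CC3(C)C)C4(OOCO4)CC[C@H]1O2 | intermediate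
3 | kobusone, (1R,4R,5R,9S)-4,5-epoxy-13-norcaryophyllan-8-one | C[C@@]12CC[C@@H]3[C@H](CC3(C)C)C(=O)CC[C@H]1O2 | intermediate
4 | 4-methylpent-1-yne | C#CCC(C)C | starting material
5 | C8 propargylic alcohol, (1R,4R,5R,8R,9S)-4,5-epoxy-8-(4-methylpent-1-yn-1-yl)-13-norcaryophyllan-8-ol | C[C@@]12CC[C@@H]3[C@H](CC3(C)C)[C@@](O)(C#CCC(C)C)CC[C@H]1O2 | intermediate
6 | syncarpic acid, 2,2,4,4-tetramethylcyclohexane-1,3,5-trione | CC1(C)C(=O)CC(=O)C(C)(C)C1=O | starting material
7 | syncarpic acid chloride, 5-chloro-2,2,6,6-tetramethylcyclohex-4-ene-1,3-dione | O=C1C=C(Cl)C(C)(C)C(=O)C1(C)C | intermediate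
8 | potassium alkoxide of 5 (C8–O− K+); not isolated | C[C@@]12CC[C@@H]3[C@H](CC3(C)C)[C@@]([O-])(C#CCC(C)C)CC[C@H]1O2.[K+] | intermediate
9 | tertiary propargyl enol ether: 2,2,6,6-tetramethylcyclohex-4-ene-1,3-dione carrying at C5 the C8–O oxygen of 5 (8R) | C[C@@]12CC[C@@H]3[C@H](CC3(C)C)[C@@](OC4=CC(=O)C(C)(C)C(=O)C4(C)C)(C#CCC(C)C)CC[C@H]1O2 | intermediate
10 | allenyl triketone: 2,2,4,4-tetramethylcyclohexane-1,3,5-trione whose C6 (= C4a') bears the isobutyl-substituted allene carbon C4', joined through C13 to ring carbon C8 (C4'=C13=C8) of the 4,5-epoxy-norcaryophyllane; not isolated | C[C@@]12CC[C@@H]3[C@H](CC3(C)C)C(=C=C(CC(C)C)C4C(=O)C(C)(C)C(=O)C(C)(C)C4=O)CC[C@H]1O2 | intermediate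
11 | 1-oxatriene: 6-ylidene-2,2,4,4-tetramethylcyclohexane-1,3,5-trione with C4a'=C4'(isobutyl)–C13H=C8; not isolated | C[C@@]12CC[C@@H]3[C@H](CC3(C)C)C(=CC(CC(C)C)=C4C(=O)C(C)(C)C(=O)C(C)(C)C4=O)CC[C@H]1O2 | intermediate
12 | spiro 2H-pyran epoxide: 4'-isobutyl-6',6',8',8'-tetramethyl-2'H-chromene-5',7'-dione (C3'=C4', C4a'=C8a') spiro-fused through C2' = C8 to the (1R,4R,5R,9S)-4,5-epoxy-norcaryophyllane, C8 arranged as in the target | C[C@@]12CC[C@@H]3[C@H](CC3(C)C)[C@]4(CC[C@H]1O2)C=C(CC(C)C)C5=C(O4)C(C)(C)C(=O)C(C)(C)C5=O | intermediate
13 | spiro dihydropyran epoxide: 12 with C3'H2–C4'H saturated, (1R,4R,5R,8S,9S,4'S), isobutyl cis to C9 | C[C@@]12CC[C@@H]3[C@H](CC3(C)C)[C@]4(CC[C@H]1O2)C[C@H](CC(C)C)C5=C(O4)C(C)(C)C(=O)C(C)(C)C5=O | intermediate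
14 | allylic alcohol: (1R,5R,8S,9S,4'S)-4(12)-en-5-ol with exocyclic C4=C12H2 | C=C1CC[C@@H]2[C@H](CC2(C)C)[C@]2(CC[C@H]1O)C[C@H](CC(C)C)C1=C(O2)C(C)(C)C(=O)C(C)(C)C1=O | intermediate
15 | exo-methylene enone: (1R,8S,9S,4'S)-4(12)-en-5-one | C=C1CC[C@@H]2[C@H](CC2(C)C)[C@]2(CCC1=O)C[C@H](CC(C)C)C1=C(O2)C(C)(C)C(=O)C(C)(C)C1=O | intermediate
16 | (1R,3Z,8S,9S,4'S)-3-en-5-one with C4 methyl | C/C1=C/C[C@@H]2[C@H](CC2(C)C)[C@]2(CCC1=O)C[C@H](CC(C)C)C1=C(O2)C(C)(C)C(=O)C(C)(C)C1=O | intermediate
17 | tomentodione P, (1R,3Z,5S,8S,9S,4'S)-3-en-5-ol | C/C1=C/C[C@@H]2[C@H](CC2(C)C)[C@]2(CC[C@@H]1O)C[C@H](CC(C)C)C1=C(O2)C(C)(C)C(=O)C(C)(C)C1=O | target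

Total step count: 10.
Longest linear sequence: 9 steps, from 1 to 17 through steps 1, 2 and 4 to 10; step 3 is a one-step side branch.

Steps most likely to fail

Step 4. The addition of the hindered tertiary alkoxide to the β-carbon next to a quaternary centre may be slow. The C8 alkoxide could then attack the 4,5-epoxide across the ring or fragment back to ketone and acetylide. The fallback sets out from 5 and 7 and avoids any metal alkoxide. Chloride 7 is first treated with DABCO (MeCN, rt) to give the vinylogous acylammonium chloride F1, a cationic and far more electrophilic enone. Neutral alcohol 5 is then added to F1 with iPr2NEt (MeCN, 40 °C), DABCO leaves, and the route is rejoined at 9.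

Step 5. Five-ring O–C13 closure to a furan may compete with the six-ring closure, or equilibration may settle on the unwanted C8 epimer; poor facial selectivity in step 6 would add to this. The fallback sets out from 1 and 6 and replaces the rearrangement by a cycloaddition. Knoevenagel condensation of 6 with commercial 3-methylbutanal (pyrrolidine, AcOH, CH2Cl2, rt) should give the isobutyl-substituted enetrione F2. Heating F2 in situ with 1 (PhMe, 80 °C) should give an inverse-demand hetero-Diels–Alder reaction with the exocyclic C8=C13 bond, which is the only alkene of 1. O1'–C8 and C13–C4' form suprafacially on the exposed alkene face, both stereocentres are set kinetically, and the diastereomers would be separated by chromatography. The route is rejoined at 13.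

Step 10. The conformational bias of the folded nine-membered enone may override the catalyst and give mainly the 5R alcohol. The fallback sets out from 16 and relies on substrate control followed by inversion. Luche reduction (NaBH4, CeCl3·7H2O, MeOH, −40 °C) should give the substrate-preferred allylic alcohol. Should this be the 5R epimer F3, Mitsunobu inversion (4-nitrobenzoic acid, PPh3, DIAD, THF, 0 °C) should give the 5S 4-nitrobenzoate F4. Methanolysis (K2CO3, MeOH, rt) then rejoins the route at 17.

Further compounds
F1 | step 4 | 1-(4,4,6,6-tetramethyl-3,5-dioxocyclohex-1-en-1-yl)-1,4-diazabicyclo[2.2.2]octan-1-ium chloride | O=C1C=C([N+]23CCN(CC2)CC3)C(C)(C)C(=O)C1(C)C.[Cl-]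
F2 | step 5 | 2,2,4,4-tetramethyl-6-(3-methylbutylidene)cyclohexane-1,3,5-trione | CC(C)CC=C1C(=O)C(C)(C)C(=O)C(C)(C)C1=O
F3 | step 10 | 5-epi-tomentodione P, the (5R)-alcohol | C/C1=C/C[C@@H]2[C@H](CC2(C)C)[C@]2(CC[C@H]1O)C[C@H](CC(C)C)C1=C(O2)C(C)(C)C(=O)C(C)(C)C1=O
F4 | step 10 | tomentodione P 5-O-(4-nitrobenzoate), 5S | C/C1=C/C[C@@H]2[C@H](CC2(C)C)[C@]2(CC[C@@H]1OC(=O)c1ccc(cc1)[N+](=O)[O-])C[C@H](CC(C)C)C1=C(O2)C(C)(C)C(=O)C(C)(C)C1=O
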